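## Structural features

Isolophirone C is an achiral, fully aromatic benzofuran (ring A = benzo ring C3a–C7a, ring B = furan O1/C2/C3) carrying three oxygenated aryl units. These are a 4-hydroxyphenyl group (ring C) on C2, a 2,4-dihydroxybenzoyl group (ring D) on C3, and on C5 a CH2–CH2–C(=O) chain that ends in a second 2,4-dihydroxyphenyl ring (ring E). There is no stereocentre, so the problem is one of connectivity and regiochemistry only. Rings D and E are the same resorcinol ketone unit attached in two ways (diaryl ketone at C3, alkyl aryl ketone on the C5 chain), and ring C differs from them by a single oxygen, so C2 and C3 must receive two easily confused aryl groups in a defined order. The fragile features are the five free phenols, the enolisable chain ketone, and the C2=C3–C(=O) vinylogous ester, whose C2 can be attacked under base by the ortho-hydroxyl of ring D with opening of ring B. The real difficulty is the crowded, tetrasubstituted C2=C3 bond with an unambiguous aryl/aroyl assignment, followed by release of five phenols next to two chelating ketones. The key step uses the fact that C2 carries O1 and an aryl group, so it is at the oxidation level of an ester carbonyl carbon, while C3 carries a ketone and is therefore the carbon of a carbonyl-stabilised phosphorus ylide. A Wittig olefination between these two atoms closes ring B.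

## Logic of the disconnections

16 ⇒ 15. The five phenol O–H bonds are traced back to five O–CH3 bonds. Free phenols would not survive ylide, acyl chloride, Grignard or palladium chemistry, and methyl ethers are already present in the commercial building blocks. The gain is that every earlier intermediate is neutral and non-chelating. The demand is one operation that cleaves five ethers, three of them para to a ketone, without harming ring B or the chain.

15 ⇒ 12 + 14. The cut is the bond between C5 of ring A and the first CH2 of the chain. This removes the whole ring E ketone chain as one block and leaves only a bromine on ring A, which is inert in all earlier steps. The enolisable chain ketone is thus created only after the ylide chemistry is over. The forward step must couple a homoenolate equivalent with an aryl bromide without β-hydride elimination.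

14 ⇒ 13. The two C–C bonds from the carbinol carbon to the two CH2 groups are cut. The strained ring stores the homoenolate in stable form, and the precursor is a commercial ester. The forward step is a titanium-mediated cyclopropanation of an electron-rich, ortho-substituted benzoate.

12 ⇒ 10 (key disconnection). The C2=C3 bond of ring B is cut, so that C2 becomes an ester carbonyl carbon on the ring A oxygen and C3 becomes a ylide carbon. Ring B disappears, and the 2-aryl and 3-aroyl groups become two acyl groups introduced separately, one on oxygen and one on carbon. The forward step asks a stabilised ylide to olefinate an ester intramolecularly, faster than acyl groups can migrate.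

10 ⇒ 7 + 8 (through 9). The ester C(=O)–O bond is cut. Making this bond last means the aryl ester never meets the strong base used for ylide formation. The forward step must free the phenol without protonating the keto-ylide and acylate it at once. A neutral ortho-hydroxy keto-ylide can tautomerise to a phenoxide/acylphosphonium pair, which could close onto the wrong carbonyl with loss of Ph3PO.

7 ⇒ 3 + 4 (through 5 and 6). The bond between the ylide carbon and the ring D carbonyl carbon is cut, which reduces the keto-ylide to a benzylic ylide and a commercial acyl chloride. The phenol must carry a mask that is not an acyl donor and that comes off without acid, hence a silyl ether. The forward step needs two equivalents of base, because the first-formed acylphosphonium salt is more acidic than its precursor.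

3 ⇒ 2 ⇒ 1. The O–Si bond and then the benzylic C–P bond are cut. An ortho-hydroxybenzyl alcohol ionises under acid, so phosphorus can replace the hydroxyl directly and no benzylic halide is needed. In 1 the bromine is para to the phenol oxygen, which maps onto C5 of ring A.

## Other disconnections considered

Alternative 1: The cut is the bond between the ring D carbonyl carbon and ring D, together with the ring D C–O bond ortho to it. In the forward step, fluoride releases 5-(benzyloxy)-3-chlorobenzyne A3 from its silyl triflate precursor A4. The carboxylate of the benzofuran-3-carboxylic acid A2 adds to the aryne carbon remote from chlorine, and the aryl anion takes over the acyl group through a four-membered transition state to give the ortho-hydroxy ketone A1.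
- In its favour: the hindered diaryl ketone and its ortho-hydroxyl form together under nearly neutral conditions. The chlorine directs the regiochemistry. The phenols are unmasked at the end by hydrogenolysis and not by a boron halide, and on that point it is the better plan.
- Against it here: no ring is formed, so ring B must still be built, now as the acid A2 with an electrophilic enone chain. Protonation of the aryl anion by the acid gives the plain aryl ester and competes with acyl transfer. The final hydrogenation must remove four benzyl groups and an aryl chloride and saturate the alkene while sparing two ketones. A4 and A2 each need several steps.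
- Comparison: the chosen plan fixes the C2/C3 assignment while it builds the ring, and uses commercial acyl chlorides. Alternative 1 is its equal in regiochemical certainty at ring D but is clearly longer.

Alternative 2: Both aryl–C(=O) bonds to rings D and E are cut at once. In the forward step, the diacid A6 and two molecules of resorcinol A7 undergo a double Friedel–Crafts/Fries-type acylation at C4 of each resorcinol in BF3·OEt2 or P2O5/MeSO3H to give the mono-methyl ether A5.
- In its favour: both resorcinol ketones arrive in one step with four phenols unprotected, and only one methyl ether is left to cleave. On protecting-group burden it is the better plan.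
- Against it here: the two acids differ greatly. The C3 acid is a hindered vinylogous carbonate, giving a stabilised and sluggish acylium ion, and it is prone to protodecarboxylation in hot acid. The arylpropanoic acid can cyclise onto ring A to an indanone. Resorcinol can be acylated twice. Ring B is again not addressed, and A6 would need a sequence of about the same length as the one leading to 12.
- Comparison: the chosen plan forms each ketone from a pre-formed acyl unit at a defined site, so it relies on no electrophilic aromatic selectivity. Alternative 2 is the equal in convergence on paper but weaker in mechanism.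

Alternative 3: The cut is C3–C3a and O1–C2, which divides the target into a chalcone and a dihydrochalcone along the biosynthetic seam. In the forward step, Ag2O oxidises the phenols of A9 and A10. The Cα radical of A9 couples with the ortho carbon of the phenoxyl from A10, and the rearomatised phenol adds to the quinone methide to close the trans-dihydrofuran A8 (racemic). Dehydrogenation and demethylation would follow.
- In its favour: it is by far the shortest route. Both partners come from one Claisen–Schmidt condensation, and two bonds and ring B form in one step. On step economy it is the better plan, and in the final demethylation it is the equal.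
- Against it here: nothing enforces cross-coupling over homo-dimerisation of either phenol. The two phenols differ in oxidation potential. The Cα radical of A9 is weakened by the adjacent carbonyl. An additional oxidation of the free-phenol dihydrobenzofuran A8 to the aromatic furan is needed. The trans stereochemistry that is set is then destroyed.
- Comparison: the chosen plan is longer, but every bond is formed by a two-electron step between partners that can react in only one way.

Key step: step 5

Remark on the chemistry: the connectivity of 10 and 12 was checked atom by atom (bromine para to the ester oxygen in 10, hence at C5 in 12) and needs no correction. The design change is the phenol mask: a silyl ether removed by fluoride and acylated in the same flask, so that no free ortho-hydroxy keto-ylide and no acid meet the keto-ylide.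

## Route

Step 1
Reactants: 1 5-bromo-2-hydroxybenzyl alcohol
Product: 2 (5-bromo-2-hydroxybenzyl)triphenylphosphonium bromide
Conditions: PPh3·HBr (1.05 equiv), MeCN, reflux
Reagents that add atoms: triphenylphosphine hydrobromide, Br.c1ccc(cc1)P(c1ccccc1)c1ccccc1
Why: Acid-promoted ionisation of the ortho-hydroxybenzyl alcohol (ortho-quinone methide/benzylic cation) and capture by PPh3 is the standard direct phosphonium salt synthesis from salicyl alcohols; the aryl bromide is inert.

Step 2
Reactants: 2 (5-bromo-2-hydroxybenzyl)triphenylphosphonium bromide
Product: 3 {5-bromo-2-[(tert-butyldimethylsilyl)oxy]benzyl}triphenylphosphonium bromide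
Conditions: TBSCl, imidazole, DMF, rt
Reagents that add atoms: tert-butyldimethylsilyl chloride, CC(C)(C)[Si](C)(C)Cl
Why: Standard silylation of a phenol; the silyl ether is not an acyl donor, so the ylide made next cannot undergo a premature Wittig closure, and it is later removed by fluoride without acid; the phosphonium should pair with the more lipophilic bromide on extraction.

Step 3
Reactants: 3 {5-bromo-2-[(tert-butyldimethylsilyl)oxy]benzyl}triphenylphosphonium bromide; 4 2,4-dimethoxybenzoyl chloride
Product: 7 2-{5-bromo-2-[(tert-butyldimethylsilyl)oxy]phenyl}-1-(2,4-dimethoxyphenyl)-2-(triphenyl-λ5-phosphanylidene)ethan-1-one, via benzylidenephosphorane 5 (not isolated), via acylphosphonium chloride 6 (not isolated)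
Conditions: NaN(SiMe3)2 (2.1 equiv), THF, −78 → 0 °C; then 4 (1.0 equiv), −78 °C → rt
Reagents that add atoms: none
Why: C-acylation of a phosphorus ylide by an acyl chloride; the second equivalent of base deprotonates the far more acidic acylphosphonium salt 6, so all of the phosphonium salt is carried to the keto-stabilised ylide, and low temperature should suppress a 1,4-shift of silicon from oxygen to the ylide carbon.

Step 4
Reactants: 7 2-{5-bromo-2-[(tert-butyldimethylsilyl)oxy]phenyl}-1-(2,4-dimethoxyphenyl)-2-(triphenyl-λ5-phosphanylidene)ethan-1-one; 8 4-methoxybenzoyl chloride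
Product: 10 4-bromo-2-[2-(2,4-dimethoxyphenyl)-2-oxo-1-(triphenyl-λ5-phosphanylidene)ethyl]phenyl 4-methoxybenzoate, via ammonium phenolate 9 (not isolated)
Conditions: Bu4NF (1.05 equiv), THF, 0 °C; then 8 (1.1 equiv), 0 °C → rt
Reagents that add atoms: none
Why: Fluoride desilylation gives the phenolate 9, the strongest nucleophile present, which is O-acylated at once (ester formation from a phenolate and an acyl chloride); keeping the phenol anionic and short-lived should prevent the phenoxide/acylphosphonium tautomer from closing onto the ring D carbonyl.

Step 5
Reactants: 10 4-bromo-2-[2-(2,4-dimethoxyphenyl)-2-oxo-1-(triphenyl-λ5-phosphanylidene)ethyl]phenyl 4-methoxybenzoate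
Product: 12 [5-bromo-2-(4-methoxyphenyl)benzofuran-3-yl](2,4-dimethoxyphenyl)methanone, via oxaphosphetane 11 (not isolated)
Conditions: Et3N (0.2 equiv), toluene (0.02 M), 110 °C
Reagents that add atoms: none
Why: The ylide carbon of 10 adds to the carbonyl carbon of the neighbouring aryl 4-methoxybenzoate, the betaine closes to the cis-fused oxaphosphetane 11, and cycloreversion expels Ph3PO to leave the C2=C3 bond of the aromatic furan. The closest known reaction type is the intramolecular Wittig olefination of ester carbonyls by ortho-acyloxybenzyl ylides to benzofurans, including keto-stabilised ylides that give 3-aroyl-2-arylbenzofurans. Ring B closes in the 5-exo-trig mode, since C3 attacks C2 while the C=O being attacked lies outside the new ring. No stereocentre is created, because the two tetrahedral carbons of 11 are lost on elimination. The selectivity needed is olefination ahead of acyl transfer: opening of the betaine with loss of the ring A phenoxide could let it re-close on the other carbonyl and exchange the C2 and C3 aryl groups, and the ylide oxygen could also attack the ester. The substrate secures this because only the ester carbonyl is within five-membered reach of the ylide carbon and it is the most electrophilic carbonyl (aryl ester), whereas the ylide's own ketone is enolate-like, electron-rich and shielded by its ortho-methoxy group, so even a reversibly opened betaine should return to the 4-methoxybenzoyl carbon. Aromatisation and the strong P=O bond make the productive collapse irreversible, dilution and heat favour the unimolecular closure, and Et3N removes traces of acid that would protonate the ylide.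

Step 6
Reactants: 13 methyl 2,4-dimethoxybenzoate
Product: 14 1-(2,4-dimethoxyphenyl)cyclopropan-1-ol
Conditions: EtMgBr (3 equiv), Ti(OiPr)4 (0.5 equiv), THF, 0 °C → rt; aq. NH4Cl
Reagents that add atoms: ethylmagnesium bromide, CC[Mg]Br
Why: Kulinkovich cyclopropanation: the titanacyclopropane formed from two ethyl groups acts as a 1,2-dicarbanion towards the ester and supplies both CH2 groups; methyl benzoates are standard substrates.

Step 7
Reactants: 12 [5-bromo-2-(4-methoxyphenyl)benzofuran-3-yl](2,4-dimethoxyphenyl)methanone; 14 1-(2,4-dimethoxyphenyl)cyclopropan-1-ol
Product: 15 3-[3-(2,4-dimethoxybenzoyl)-2-(4-methoxyphenyl)benzofuran-5-yl]-1-(2,4-dimethoxyphenyl)propan-1-one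
Conditions: Pd(OAc)2 (5 mol %), XPhos (10 mol %), Cs2CO3 (2 equiv), toluene, 80 °C
Reagents that add atoms: none
Why: Palladium-catalysed ring-opening cross-coupling of a cyclopropanol with an aryl bromide: oxidative addition, formation of the palladium cyclopropoxide, β-carbon elimination to the palladium homoenolate and reductive elimination give the β-aryl ketone; the bulky biaryl phosphine should favour reductive elimination over β-hydride elimination.

Step 8
Reactants: 15 3-[3-(2,4-dimethoxybenzoyl)-2-(4-methoxyphenyl)benzofuran-5-yl]-1-(2,4-dimethoxyphenyl)propan-1-one
Product: 16 isolophirone C, 3-[3-(2,4-dihydroxybenzoyl)-2-(4-hydroxyphenyl)benzofuran-5-yl]-1-(2,4-dihydroxyphenyl)propan-1-one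
Conditions: BBr3 (15 equiv), CH2Cl2, −78 °C → rt; then H2O
Reagents that add atoms: none
Why: Lewis-acid cleavage of aryl methyl ethers by BBr3; the two ethers ortho to the ketones go first through boron chelates, excess reagent and time should cleave the other three, and neither the benzofuran nor the ketones are attacked.

## Compound list

1 | 5-bromo-2-hydroxybenzyl alcohol | OCc1cc(Br)ccc1O | starting material
2 | (5-bromo-2-hydroxybenzyl)triphenylphosphonium bromide | Oc1ccc(Br)cc1C[P+](c1ccccc1)(c1ccccc1)c1ccccc1.[Br-] | intermediate
3 | {5-bromo-2-[(tert-butyldimethylsilyl)oxy]benzyl}triphenylphosphonium bromide | CC(C)(C)[Si](C)(C)Oc1ccc(Br)cc1C[P+](c1ccccc1)(c1ccccc1)c1ccccc1.[Br-] | intermediate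
4 | 2,4-dimethoxybenzoyl chloride | COc1ccc(C(Cl)=O)c(OC)c1 | starting material
5 | {5-bromo-2-[(tert-butyldimethylsilyl)oxy]benzylidene}triphenyl-λ5-phosphane (benzylic ylide) | CC(C)(C)[Si](C)(C)Oc1ccc(Br)cc1C=P(c1ccccc1)(c1ccccc1)c1ccccc1 | intermediate (not isolated)
6 | [1-{5-bromo-2-[(tert-butyldimethylsilyl)oxy]phenyl}-2-(2,4-dimethoxyphenyl)-2-oxoethyl]triphenylphosphonium chloride (racemic) | CC(C)(C)[Si](C)(C)Oc1ccc(Br)cc1C(C(=O)c1ccc(OC)cc1OC)[P+](c1ccccc1)(c1ccccc1)c1ccccc1.[Cl-] | intermediate (not isolated)
7 | 2-{5-bromo-2-[(tert-butyldimethylsilyl)oxy]phenyl}-1-(2,4-dimethoxyphenyl)-2-(triphenyl-λ5-phosphanylidene)ethan-1-one | CC(C)(C)[Si](C)(C)Oc1ccc(Br)cc1C(=P(c1ccccc1)(c1ccccc1)c1ccccc1)C(=O)c1ccc(OC)cc1OC | intermediate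
8 | 4-methoxybenzoyl chloride | COc1ccc(cc1)C(Cl)=O | starting material
9 | tetrabutylammonium 4-bromo-2-[2-(2,4-dimethoxyphenyl)-2-oxo-1-(triphenyl-λ5-phosphanylidene)ethyl]phenolate | [O-]c1ccc(Br)cc1C(=P(c1ccccc1)(c1ccccc1)c1ccccc1)C(=O)c1ccc(OC)cc1OC.CCCC[N+](CCCC)(CCCC)CCCC | intermediate (not isolated)
10 | 4-bromo-2-[2-(2,4-dimethoxyphenyl)-2-oxo-1-(triphenyl-λ5-phosphanylidene)ethyl]phenyl 4-methoxybenzoate | COc1ccc(cc1)C(=O)Oc1ccc(Br)cc1C(=P(c1ccccc1)(c1ccccc1)c1ccccc1)C(=O)c1ccc(OC)cc1OC | intermediate (precursor of the key step)
11 | cis-fused 1,2-oxaphosphetane across C2 and C3 of 5-bromo-3-(2,4-dimethoxybenzoyl)-2-(4-methoxyphenyl)-2,3-dihydrobenzofuran, with O on C2 and PPh3 on C3 (racemic, relative configuration drawn) | COc1ccc(cc1)[C@@]23Oc4ccc(Br)cc4[C@]2(C(=O)c2ccc(OC)cc2OC)P(c2ccccc2)(c2ccccc2)(c2ccccc2)O3 | intermediate (not isolated)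
12 | [5-bromo-2-(4-methoxyphenyl)benzofuran-3-yl](2,4-dimethoxyphenyl)methanone | COc1ccc(cc1)-c1oc2ccc(Br)cc2c1C(=O)c1ccc(OC)cc1OC | intermediate (product of the key step)
13 | methyl 2,4-dimethoxybenzoate | COC(=O)c1ccc(OC)cc1OC | starting material
14 | 1-(2,4-dimethoxyphenyl)cyclopropan-1-ol | COc1ccc(C2(O)CC2)c(OC)c1 | intermediate
15 | 3-[3-(2,4-dimethoxybenzoyl)-2-(4-methoxyphenyl)benzofuran-5-yl]-1-(2,4-dimethoxyphenyl)propan-1-one | COc1ccc(cc1)-c1oc2ccc(CCC(=O)c3ccc(OC)cc3OC)cc2c1C(=O)c1ccc(OC)cc1OC | intermediate
16 | isolophirone C, 3-[3-(2,4-dihydroxybenzoyl)-2-(4-hydroxyphenyl)benzofuran-5-yl]-1-(2,4-dihydroxyphenyl)propan-1-one | O=C(CCc1ccc2oc(-c3ccc(O)cc3)c(C(=O)c3ccc(O)cc3O)c2c1)c1ccc(O)cc1O | target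

## Step count and risks

Total step count: 8. Longest linear sequence: 7 steps (steps 1, 2, 3, 4, 5, 7 and 8, from 1 to 16); step 6 is a one-step side branch.

Step 5 (key step). The most likely failure is slow addition of the crowded, weakly nucleophilic ylide carbon to a donor-substituted benzoate. That would leave time for acyl migration through ring-opening of the betaine, which scrambles the aryl groups between C2 and C3, or for loss of the ester to adventitious water. Fallback: set out from 2 and carry out the well-established variant with the more nucleophilic benzylic ylide. Treating 2 with 8 and Et3N in refluxing toluene (O-acylation, then intramolecular ester Wittig) should give 5-bromo-2-(4-methoxyphenyl)benzofuran F1. Friedel–Crafts acylation of F1 at C3, the most nucleophilic position of a 2-arylbenzofuran, with 4 and SnCl4 in CH2Cl2 returns to the route at 12.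

Step 3. The hindered ylide 5 may be acylated slowly. Proton transfer between 6 and unreacted 5, O-acylation of 7, attack of the amide base on 4, or a shift of silicon from oxygen to the ylide carbon could then compete. Fallback: set out from 2 and reverse the order of the acylations without a protecting group. O-acylation of 2 with 8 (one equivalent, Et3N, CH2Cl2, 0 °C) should give [5-bromo-2-(4-methoxybenzoyloxy)benzyl]triphenylphosphonium bromide F2. C-acylation of its ylide with 4 and Et3N at room temperature, below the temperature at which the benzylic ylide closes, then returns to the route at 10. The risk there is premature Wittig closure to the 3-unsubstituted benzofuran.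

Step 7. β-Hydride elimination from the palladium homoenolate would give the aryl vinyl ketone and Heck-type enones. Base-induced ring opening of 14 to the propiophenone before it reaches palladium is the other risk. Fallback: set out from 12 and use a Heck arylation of a secondary allylic alcohol. Addition of CH2=CHMgBr to 2,4-dimethoxybenzaldehyde F3 gives 1-(2,4-dimethoxyphenyl)prop-2-en-1-ol F4 (racemic). Coupling F4 with 12 under ligand-free phase-transfer conditions (Pd(OAc)2, Bu4NCl, NaHCO3, DMF, 80 °C) should give the saturated ketone directly, by β-hydride elimination towards the carbinol and tautomerisation, returning to the route at 15.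

Step 8. Cleavage of the three methoxy groups para to boron-complexed ketones may be incomplete, or long exposure to the Lewis acid may degrade the product. Fallback: set out from 15 and deprotect in two stages by two mechanisms. BCl3 in CH2Cl2 at 0 °C should cleave only the two chelation-activated ortho ethers to give (2-hydroxy-4-methoxyphenyl){5-[3-(2-hydroxy-4-methoxyphenyl)-3-oxopropyl]-2-(4-methoxyphenyl)benzofuran-3-yl}methanone F5. Nucleophilic dealkylation of the remaining three ethers of F5 in molten pyridinium chloride (about 190 °C), acidic conditions under which the phenoxide-triggered opening of ring B cannot occur, returns to the route at 16.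

## Further compounds

F1 | step 5 | 5-bromo-2-(4-methoxyphenyl)benzofuran | COc1ccc(cc1)-c1cc2cc(Br)ccc2o1
F2 | step 3 | [5-bromo-2-(4-methoxybenzoyloxy)benzyl]triphenylphosphonium bromide | COc1ccc(cc1)C(=O)Oc1ccc(Br)cc1C[P+](c1ccccc1)(c1ccccc1)c1ccccc1.[Br-]
F3 | step 7 | 2,4-dimethoxybenzaldehyde | COc1ccc(C=O)c(OC)c1
F4 | step 7 | 1-(2,4-dimethoxyphenyl)prop-2-en-1-ol (racemic) | COc1ccc(C(O)C=C)c(OC)c1
F5 | step 8 | (2-hydroxy-4-methoxyphenyl){5-[3-(2-hydroxy-4-methoxyphenyl)-3-oxopropyl]-2-(4-methoxyphenyl)benzofuran-3-yl}methanone | COc1ccc(cc1)-c1oc2ccc(CCC(=O)c3ccc(OC)cc3O)cc2c1C(=O)c1ccc(OC)cc1O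
A1 | alternative 1 | (E)-3-[3-(4-benzyloxy-2-chloro-6-hydroxybenzoyl)-2-(4-benzyloxyphenyl)benzofuran-5-yl]-1-(2,4-dibenzyloxyphenyl)prop-2-en-1-one | O=C(c1c(Cl)cc(OCc2ccccc2)cc1O)c1c(-c2ccc(OCc3ccccc3)cc2)oc2ccc(/C=C/C(=O)c3ccc(OCc4ccccc4)cc3OCc3ccccc3)cc12
A2 | alternative 1 | (E)-2-(4-benzyloxyphenyl)-5-[3-(2,4-dibenzyloxyphenyl)-3-oxoprop-1-en-1-yl]benzofuran-3-carboxylic acid | OC(=O)c1c(-c2ccc(OCc3ccccc3)cc2)oc2ccc(/C=C/C(=O)c3ccc(OCc4ccccc4)cc3OCc3ccccc3)cc12
A3 | alternative 1 | 5-(benzyloxy)-3-chlorobenzyne | ClC1=CC(OCc2ccccc2)=CC#C1
A4 | alternative 1 | 5-(benzyloxy)-3-chloro-2-(trimethylsilyl)phenyl trifluoromethanesulfonate | C[Si](C)(C)c1c(Cl)cc(OCc2ccccc2)cc1OS(=O)(=O)C(F)(F)F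
A5 | alternative 2 | isolophirone C mono-methyl ether, (2,4-dihydroxyphenyl){5-[3-(2,4-dihydroxyphenyl)-3-oxopropyl]-2-(4-methoxyphenyl)benzofuran-3-yl}methanone | COc1ccc(cc1)-c1oc2ccc(CCC(=O)c3ccc(O)cc3O)cc2c1C(=O)c1ccc(O)cc1O
A6 | alternative 2 | 5-(2-carboxyethyl)-2-(4-methoxyphenyl)benzofuran-3-carboxylic acid | COc1ccc(cc1)-c1oc2ccc(CCC(O)=O)cc2c1C(O)=O
A7 | alternative 2 | resorcinol | Oc1cccc(O)c1
A8 | alternative 3 | trans-3-(2,4-dimethoxybenzoyl)-5-[3-(2,4-dimethoxyphenyl)-3-oxopropyl]-2-(4-hydroxyphenyl)-2,3-dihydrobenzofuran (racemic, one enantiomer drawn) | COc1ccc(C(=O)CCc2ccc3O[C@@H](c4ccc(O)cc4)[C@H](C(=O)c4ccc(OC)cc4OC)c3c2)c(OC)c1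
A9 | alternative 3 | (E)-1-(2,4-dimethoxyphenyl)-3-(4-hydroxyphenyl)prop-2-en-1-one | COc1ccc(C(=O)/C=C/c2ccc(O)cc2)c(OC)c1
A10 | alternative 3 | 1-(2,4-dimethoxyphenyl)-3-(4-hydroxyphenyl)propan-1-one | COc1ccc(C(=O)CCc2ccc(O)cc2)c(OC)c1
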